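## Retrosynthetic overview

1. The target is read as guaiacyl ring A, an inner dihydrobenzofuran (benzene ring B, dihydrofuran ring C) and an outer dihydrobenzofuran (dihydrofuran ring D, benzene ring E) that carries the (E)-propenol. The three CH2OH groups are carried as ethyl esters and the phenol as a pivalate, and one hydride reduction at the end unmasks all four.
2. Key disconnection: the bond from C5 of ring B to C2 of ring D, formed by an enantioselective dearomative conjugate arylation of a flat, achiral benzofuran-3-carboxylate (rings D and E) with the arylboronic acid of the A–B–C fragment. C2 is set by the catalyst and C3 by equilibration to trans.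
3. Enabling feature: in ring D the atoms O1–C2–C3 and the CH2OH carbon on C3 are, one oxidation level up, the O–CH=C–C=O unit of a benzofuran-3-carboxylate. C2 is therefore the β-carbon of a vinylogous carbonate inside a weakly aromatic furan, and it is the carbon at which aryl–palladium species add to benzofurans.
4. Ring C is made with the same polarity in precedented form: asymmetric conjugate arylation of a chromone (sets C2), then oxidative ring contraction of the pyranone to the dihydrofuran (relays C3).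
5. Ring order: pyranone (step 3), contracted to ring C (step 5); furan ring D built aromatic (step 7) and dearomatized in step 8; side chain by Heck reaction (step 9); global reduction (step 10).

Key step: step 8

Remark on the chemistry: the (R) antipode of the t-BuPyOx ligand in steps 4 and 8 is assigned by analogy with the known facial sense of this catalyst on cyclic enones and is to be confirmed on the first flavanone adduct; the (S) ligand is used if the sense proves opposite.

## Route

Step 1
Reactants: 1 4-bromo-2-methoxyphenol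
Product: 2 4-bromo-2-methoxyphenyl pivalate
Conditions: PivCl, Et3N, DMAP (cat.), CH2Cl2, 0 °C to rt
Reagents that add atoms: pivaloyl chloride, CC(C)(C)C(=O)Cl
Why: Acylation of the phenol under nucleophilic catalysis should be clean, and the pivalate is chosen because it lowers the electron density and migratory aptitude of ring A for step 5 and is removed by the final hydride reduction.

Step 2
Reactants: 2 4-bromo-2-methoxyphenyl pivalate
Product: 3 [3-methoxy-4-(pivaloyloxy)phenyl]boronic acid
Conditions: B2(OH)4, Pd(OAc)2 (cat.), XPhos, KOAc, EtOH, 80 °C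
Reagents that add atoms: tetrahydroxydiboron, OB(O)B(O)O
Why: Palladium-catalysed Miyaura-type borylation of the aryl bromide with tetrahydroxydiboron should give the free boronic acid directly under weakly basic conditions that leave the hindered aryl ester intact.

Step 3
Reactants: 4 1-(5-bromo-2-hydroxy-3-methoxyphenyl)ethan-1-one; 5 N,N-dimethylformamide dimethyl acetal
Product: 7 6-bromo-8-methoxy-4H-chromen-4-one, via enaminone 6 (not isolated)
Conditions: toluene, 100 °C; then conc. HCl, CH2Cl2, rt
Reagents that add atoms: none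
Why: The methyl ketone condenses with the amide acetal to the enaminone 6 and acid then promotes intramolecular conjugate addition of the phenol with loss of dimethylamine, the standard enaminone synthesis of chromones.

Step 4
Reactants: 7 6-bromo-8-methoxy-4H-chromen-4-one; 3 [3-methoxy-4-(pivaloyloxy)phenyl]boronic acid
Product: 8 4-[(2S)-6-bromo-8-methoxy-4-oxo-3,4-dihydro-2H-chromen-2-yl]-2-methoxyphenyl pivalate
Conditions: Pd(OCOCF3)2 (5 mol%), (R)-t-BuPyOx (6 mol%), NH4PF6 (30 mol%), H2O (5 equiv), ClCH2CH2Cl, 60 °C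
Reagents that add atoms: none
Why: Asymmetric conjugate addition of arylboronic acids to chromones under cationic divalent palladium/pyridine-oxazoline catalysis is a known route to 2-arylchroman-4-ones, the ligand selects the face of aryl transfer and so sets C2 as S, and the aryl bromide is inert because palladium stays divalent.

Step 5
Reactants: 8 4-[(2S)-6-bromo-8-methoxy-4-oxo-3,4-dihydro-2H-chromen-2-yl]-2-methoxyphenyl pivalate
Product: 10 ethyl (2S,3S)-5-bromo-7-methoxy-2-[3-methoxy-4-(pivaloyloxy)phenyl]-2,3-dihydro-1-benzofuran-3-carboxylate (2,3-trans), via enol ether 9 (not isolated)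
Conditions: PhI(OAc)2, H2SO4 (cat.), HC(OEt)3, 0 °C to rt; aq. NaHCO3 work-up
Reagents that add atoms: triethyl orthoformate, CCOC(OCC)OCC; water, O
Why: Oxidative ring contraction of flavanones with PhI(OAc)2 and acid in an orthoformate is a known route to trans-2-aryl-2,3-dihydrobenzofuran-3-carboxylates: the enol ether 9 is attacked at C3 by the hypervalent iodine reagent anti to the 2-aryl group and the ring B carbon C4a then shifts from C4 to C3 with inversion while C4 becomes the ester carbon, so C2 is untouched and C3 is relayed from it as trans, and the electron-poor pivaloyloxy group disfavors the competing shift and oxidation of ring A.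

Step 6
Reactants: 10 ethyl (2S,3S)-5-bromo-7-methoxy-2-[3-methoxy-4-(pivaloyloxy)phenyl]-2,3-dihydro-1-benzofuran-3-carboxylate
Product: 11 [(2S,3S)-3-(ethoxycarbonyl)-7-methoxy-2-[3-methoxy-4-(pivaloyloxy)phenyl]-2,3-dihydro-1-benzofuran-5-yl]boronic acid
Conditions: B2(OH)4, Pd(OAc)2 (cat.), XPhos, KOAc, EtOH, 80 °C
Reagents that add atoms: tetrahydroxydiboron, OB(O)B(O)O
Why: The same Miyaura-type borylation should convert the electron-rich aryl bromide into the boronic acid without touching the esters, and the two stereocenters are safe because the trans ester is the thermodynamic epimer and ethanol matches the ester.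

Step 7
Reactants: 12 5-bromo-2-hydroxy-3-methoxybenzaldehyde; 13 ethyl diazoacetate
Product: 15 ethyl 5-bromo-7-methoxy-1-benzofuran-3-carboxylate, via hemiacetal 14 (not isolated)
Conditions: HBF4·OEt2 (10 mol%), CH2Cl2, rt; then conc. H2SO4, rt
Reagents that add atoms: none
Why: Acid-catalysed addition of the diazoester to the aldehyde with 1,2-aryl shift and loss of nitrogen (a Roskamp-type homologation) gives the 2-aryl-3-oxopropanoate, which closes to hemiacetal 14 and is dehydrated by sulfuric acid to the aromatic benzofuran, a known one-flask synthesis of benzofuran-3-carboxylates from salicylaldehydes.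

Step 8
Reactants: 11 [(2S,3S)-3-(ethoxycarbonyl)-7-methoxy-2-[3-methoxy-4-(pivaloyloxy)phenyl]-2,3-dihydro-1-benzofuran-5-yl]boronic acid; 15 ethyl 5-bromo-7-methoxy-1-benzofuran-3-carboxylate
Product: 17 ethyl (2S,3S)-5-bromo-2-[(2S,3S)-3-(ethoxycarbonyl)-7-methoxy-2-[3-methoxy-4-(pivaloyloxy)phenyl]-2,3-dihydro-1-benzofuran-5-yl]-7-methoxy-2,3-dihydro-1-benzofuran-3-carboxylate (ring D 2,3-trans), via cis ester 16 (not isolated)
Conditions: 15 (2 equiv), Pd(OCOCF3)2 (10 mol%), (R)-t-BuPyOx (12 mol%), NH4PF6 (30 mol%), H2O (5 equiv), ClCH2CH2Cl, 60 °C; filtration through SiO2; then DBU (20 mol%), toluene, 60 °C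
Reagents that add atoms: none
Why: Proposed new method: transmetalation of boronic acid 11 to the cationic divalent palladium–t-BuPyOx complex gives an aryl–palladium species that should add syn across the C2=C3 bond of 15 with the aryl group at the unsubstituted C2 (the β-carbon of the O–C2=C3–C=O vinylogous carbonate and the position at which Heck-type arylation of benzofurans takes place), and protonolysis of the resulting palladium enolate by water releases the dearomatized adduct and regenerates divalent palladium, so neither oxidant nor reductant is needed. The closest known reaction types are the divalent-palladium/t-BuPyOx conjugate addition of arylboronic acids to chromones (used in step 4) and the Heck-type C2 arylation of benzofurans. No ring is closed; the furan ring D is dearomatized. The C2 stereocenter is set by the chiral ligand, which selects the face of the flat benzofuran, and the C3 stereocenter is relayed from C2, because DBU equilibrates the α-ester center of the kinetic cis adduct 16 (protonation anti to the new aryl group) to the trans ester 17. The step needs protonolysis of the enolate to outrun β-hydride elimination (which would return a flat 2-arylbenzofuran) and β-aryloxide elimination: water and NH4PF6 speed protonolysis, and the endocyclic C2–O bond lies in the ring plane, orthogonal to the enolate π system, which disfavors ring opening. The aryl bromide of 15 is not touched because palladium stays divalent, and aryl transfer to the CH terminus of this trisubstituted alkene is sterically easier than the quaternary-center-forming additions that this catalyst already performs.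

Step 9
Reactants: 17 ethyl (2S,3S)-5-bromo-2-[(2S,3S)-3-(ethoxycarbonyl)-7-methoxy-2-[3-methoxy-4-(pivaloyloxy)phenyl]-2,3-dihydro-1-benzofuran-5-yl]-7-methoxy-2,3-dihydro-1-benzofuran-3-carboxylate; 18 ethyl acrylate
Product: 19 ethyl (2S,3S)-2-[(2S,3S)-3-(ethoxycarbonyl)-7-methoxy-2-[3-methoxy-4-(pivaloyloxy)phenyl]-2,3-dihydro-1-benzofuran-5-yl]-5-[(E)-3-ethoxy-3-oxoprop-1-en-1-yl]-7-methoxy-2,3-dihydro-1-benzofuran-3-carboxylate
Conditions: Pd(OAc)2 (cat.), P(o-tol)3, Et3N, DMF, 100 °C
Reagents that add atoms: none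
Why: A Mizoroki–Heck reaction of the aryl bromide with the acrylate should give the E-cinnamate through syn insertion and syn β-hydride elimination, and the trans ester stereocenters are thermodynamically stable to the amine base.

Step 10
Reactants: 19 ethyl (2S,3S)-2-[(2S,3S)-3-(ethoxycarbonyl)-7-methoxy-2-[3-methoxy-4-(pivaloyloxy)phenyl]-2,3-dihydro-1-benzofuran-5-yl]-5-[(E)-3-ethoxy-3-oxoprop-1-en-1-yl]-7-methoxy-2,3-dihydro-1-benzofuran-3-carboxylate
Product: 20 4-[(2S,3R)-3-(hydroxymethyl)-5-[(2S,3R)-3-(hydroxymethyl)-5-[(E)-3-hydroxyprop-1-en-1-yl]-7-methoxy-2,3-dihydro-1-benzofuran-2-yl]-7-methoxy-2,3-dihydro-1-benzofuran-2-yl]-2-methoxyphenol (CNP0250921.2)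
Conditions: i-Bu2AlH (excess), CH2Cl2, −78 to 0 °C; aq. potassium sodium tartrate
Reagents that add atoms: none
Why: Hydride reduction with i-Bu2AlH converts the two saturated esters and, by 1,2-reduction, the cinnamate into primary alcohols and cleaves the aryl pivalate in the same operation, no stereocenter or alkene is touched (the descriptor at each C3 changes from S to R by priority only), and the neutral tartrate work-up spares the acid-sensitive benzylic aryl ethers and the allylic alcohol.

## Compound list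

1 | 4-bromo-2-methoxyphenol | COc1cc(Br)ccc1O | starting material
2 | 4-bromo-2-methoxyphenyl pivalate | COc1cc(Br)ccc1OC(=O)C(C)(C)C | intermediate
3 | [3-methoxy-4-(pivaloyloxy)phenyl]boronic acid | COc1cc(B(O)O)ccc1OC(=O)C(C)(C)C | intermediate
4 | 1-(5-bromo-2-hydroxy-3-methoxyphenyl)ethan-1-one | CC(=O)c1cc(Br)cc(OC)c1O | starting material
5 | N,N-dimethylformamide dimethyl acetal | COC(OC)N(C)C | starting material
6 | (E)-1-(5-bromo-2-hydroxy-3-methoxyphenyl)-3-(dimethylamino)prop-2-en-1-one (enaminone; not isolated) | CN(C)/C=C/C(=O)c1cc(Br)cc(OC)c1O | intermediate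
7 | 6-bromo-8-methoxy-4H-chromen-4-one | COc1cc(Br)cc2c(=O)ccoc12 | intermediate
8 | 4-[(2S)-6-bromo-8-methoxy-4-oxo-3,4-dihydro-2H-chromen-2-yl]-2-methoxyphenyl pivalate | COc1cc([C@H]2Oc3c(OC)cc(Br)cc3C(=O)C2)ccc1OC(=O)C(C)(C)C | intermediate
9 | 4-[(2S)-6-bromo-4-ethoxy-8-methoxy-2H-chromen-2-yl]-2-methoxyphenyl pivalate (enol ether; not isolated) | COc1cc([C@H]2Oc3c(OC)cc(Br)cc3C(OCC)=C2)ccc1OC(=O)C(C)(C)C | intermediate
10 | ethyl (2S,3S)-5-bromo-7-methoxy-2-[3-methoxy-4-(pivaloyloxy)phenyl]-2,3-dihydro-1-benzofuran-3-carboxylate (2,3-trans) | COc1cc([C@H]2Oc3c(OC)cc(Br)cc3[C@@H]2C(=O)OCC)ccc1OC(=O)C(C)(C)C | intermediate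
11 | [(2S,3S)-3-(ethoxycarbonyl)-7-methoxy-2-[3-methoxy-4-(pivaloyloxy)phenyl]-2,3-dihydro-1-benzofuran-5-yl]boronic acid | COc1cc([C@H]2Oc3c(OC)cc(B(O)O)cc3[C@@H]2C(=O)OCC)ccc1OC(=O)C(C)(C)C | intermediate
12 | 5-bromo-2-hydroxy-3-methoxybenzaldehyde | COc1cc(Br)cc(C=O)c1O | starting material
13 | ethyl diazoacetate | CCOC(=O)C=[N+]=[N-] | starting material
14 | ethyl 5-bromo-2-hydroxy-7-methoxy-2,3-dihydro-1-benzofuran-3-carboxylate (hemiacetal, racemic diastereomer mixture; not isolated) | CCOC(=O)C1C(O)Oc2c(OC)cc(Br)cc12 | intermediate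
15 | ethyl 5-bromo-7-methoxy-1-benzofuran-3-carboxylate | CCOC(=O)c1coc2c(OC)cc(Br)cc12 | intermediate
16 | ethyl (2S,3R)-5-bromo-2-[(2S,3S)-3-(ethoxycarbonyl)-7-methoxy-2-[3-methoxy-4-(pivaloyloxy)phenyl]-2,3-dihydro-1-benzofuran-5-yl]-7-methoxy-2,3-dihydro-1-benzofuran-3-carboxylate (ring D 2,3-cis; not isolated) | COc1cc([C@H]2Oc3c(OC)cc([C@H]4Oc5c(OC)cc(Br)cc5[C@H]4C(=O)OCC)cc3[C@@H]2C(=O)OCC)ccc1OC(=O)C(C)(C)C | intermediate
17 | ethyl (2S,3S)-5-bromo-2-[(2S,3S)-3-(ethoxycarbonyl)-7-methoxy-2-[3-methoxy-4-(pivaloyloxy)phenyl]-2,3-dihydro-1-benzofuran-5-yl]-7-methoxy-2,3-dihydro-1-benzofuran-3-carboxylate (ring D 2,3-trans) | COc1cc([C@H]2Oc3c(OC)cc([C@H]4Oc5c(OC)cc(Br)cc5[C@@H]4C(=O)OCC)cc3[C@@H]2C(=O)OCC)ccc1OC(=O)C(C)(C)C | intermediate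
18 | ethyl acrylate | C=CC(=O)OCC | starting material
19 | ethyl (2S,3S)-2-[(2S,3S)-3-(ethoxycarbonyl)-7-methoxy-2-[3-methoxy-4-(pivaloyloxy)phenyl]-2,3-dihydro-1-benzofuran-5-yl]-5-[(E)-3-ethoxy-3-oxoprop-1-en-1-yl]-7-methoxy-2,3-dihydro-1-benzofuran-3-carboxylate | COc1cc([C@H]2Oc3c(OC)cc([C@H]4Oc5c(OC)cc(/C=C/C(=O)OCC)cc5[C@@H]4C(=O)OCC)cc3[C@@H]2C(=O)OCC)ccc1OC(=O)C(C)(C)C | intermediate
20 | 4-[(2S,3R)-3-(hydroxymethyl)-5-[(2S,3R)-3-(hydroxymethyl)-5-[(E)-3-hydroxyprop-1-en-1-yl]-7-methoxy-2,3-dihydro-1-benzofuran-2-yl]-7-methoxy-2,3-dihydro-1-benzofuran-2-yl]-2-methoxyphenol | COc1cc([C@H]2Oc3c(OC)cc([C@H]4Oc5c(OC)cc(/C=C/CO)cc5[C@@H]4CO)cc3[C@@H]2CO)ccc1O | target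

## Step count and risks

Total step count: 10. Longest linear sequence: 8 steps (steps 1, 2, 4, 5, 6, 8, 9, 10).

Steps most likely to fail:

1. Step 8 (proposed new method). The insertion into the trisubstituted, partly aromatic C2=C3 bond may be slow, so that protodeboronation of 11 takes over. β-Hydride elimination may rearomatize the adduct and reduce the catalyst, or the facial selectivity may be poor. The fallback uses known chemistry, sets out from 11 and the chromone 7, and comes back to the route at 17. Conjugate addition of 11 to 7 under the conditions of step 4 should give the 2-arylchroman-4-one ethyl (2S,3S)-5-[(2S)-6-bromo-8-methoxy-4-oxo-3,4-dihydro-2H-chromen-2-yl]-7-methoxy-2-[3-methoxy-4-(pivaloyloxy)phenyl]-2,3-dihydro-1-benzofuran-3-carboxylate F1. Treatment with PhI(OAc)2, H2SO4 (cat.) and HC(OEt)3 as in step 5 should then pass through the enol ether ethyl (2S,3S)-5-[(2S)-6-bromo-4-ethoxy-8-methoxy-2H-chromen-2-yl]-7-methoxy-2-[3-methoxy-4-(pivaloyloxy)phenyl]-2,3-dihydro-1-benzofuran-3-carboxylate F2 and contract the pyranone to ring D, giving 17. In F1 the 2-aryl group carries a para alkoxy group and is more prone to shift and to ionization at C2 than in 8, which is why this sequence is held in reserve.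

2. Step 5. The 2-aryl group may shift instead of the ring B carbon (isoflavone formation), the flavanone may be dehydrogenated to a flavone, or the electron-rich rings may be over-oxidized. The fallback sets out from 8 and comes back at 10 by a Wolff ring contraction.
   - Trifluoroacetylation of 8 (LiN(SiMe3)2, THF, −78 °C; CF3CO2CH2CF3) should give 4-[(2S)-6-bromo-8-methoxy-4-oxo-3-(trifluoroacetyl)-3,4-dihydro-2H-chromen-2-yl]-2-methoxyphenyl pivalate F3; the low temperature is meant to prevent ring opening of the enolate to the chalcone.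
   - Deacylative diazo transfer (MsN3, Et3N, H2O, MeCN, rt) should give 4-[(2R)-6-bromo-3-diazo-8-methoxy-4-oxo-3,4-dihydro-2H-chromen-2-yl]-2-methoxyphenyl pivalate F4; the descriptor changes by priority only.
   - Irradiation (hν, 365 nm, EtOH) should trigger the Wolff rearrangement, in which the ring B carbon shifts to C3 to give the ketene 4-[(2R)-5-bromo-7-methoxy-3-(oxomethylidene)-2,3-dihydro-1-benzofuran-2-yl]-2-methoxyphenyl pivalate F5.
   - Ethanol traps the ketene, mainly as the cis ester ethyl (2S,3R)-5-bromo-7-methoxy-2-[3-methoxy-4-(pivaloyloxy)phenyl]-2,3-dihydro-1-benzofuran-3-carboxylate F6, and DBU (cat.), toluene, 60 °C should epimerize this to 10.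

3. Step 10. Conjugate reduction of the cinnamate or incomplete cleavage of the hindered pivalate may occur, and the polar, acid- and air-sensitive tetraol may be lost on aluminium salts. The fallback sets out from 17, bypasses step 9 and comes back at 20, bringing in the side chain at the alcohol oxidation level. Reduction of 17 with i-Bu2AlH (CH2Cl2, −78 to 0 °C) should give 4-[(2S,3R)-5-[(2S,3R)-5-bromo-3-(hydroxymethyl)-7-methoxy-2,3-dihydro-1-benzofuran-2-yl]-3-(hydroxymethyl)-7-methoxy-2,3-dihydro-1-benzofuran-2-yl]-2-methoxyphenol F7. Suzuki–Miyaura coupling with commercial (E)-tert-butyldimethyl{[3-(4,4,5,5-tetramethyl-1,3,2-dioxaborolan-2-yl)prop-2-en-1-yl]oxy}silane (PdCl2(dppf), K2CO3, dioxane/H2O, 80 °C) should give 4-[(2S,3R)-5-[(2S,3R)-5-[(E)-3-(tert-butyldimethylsilyloxy)prop-1-en-1-yl]-3-(hydroxymethyl)-7-methoxy-2,3-dihydro-1-benzofuran-2-yl]-3-(hydroxymethyl)-7-methoxy-2,3-dihydro-1-benzofuran-2-yl]-2-methoxyphenol F8. Desilylation with n-Bu4NF (THF, 0 °C) should then give 20.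

## Further compounds

F1 | step 8 | ethyl (2S,3S)-5-[(2S)-6-bromo-8-methoxy-4-oxo-3,4-dihydro-2H-chromen-2-yl]-7-methoxy-2-[3-methoxy-4-(pivaloyloxy)phenyl]-2,3-dihydro-1-benzofuran-3-carboxylate | COc1cc([C@H]2Oc3c(OC)cc([C@H]4Oc5c(OC)cc(Br)cc5C(=O)C4)cc3[C@@H]2C(=O)OCC)ccc1OC(=O)C(C)(C)C
F2 | step 8 | ethyl (2S,3S)-5-[(2S)-6-bromo-4-ethoxy-8-methoxy-2H-chromen-2-yl]-7-methoxy-2-[3-methoxy-4-(pivaloyloxy)phenyl]-2,3-dihydro-1-benzofuran-3-carboxylate | COc1cc([C@H]2Oc3c(OC)cc([C@H]4Oc5c(OC)cc(Br)cc5C(OCC)=C4)cc3[C@@H]2C(=O)OCC)ccc1OC(=O)C(C)(C)C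
F3 | step 5 | 4-[(2S)-6-bromo-8-methoxy-4-oxo-3-(trifluoroacetyl)-3,4-dihydro-2H-chromen-2-yl]-2-methoxyphenyl pivalate | COc1cc([C@H]2Oc3c(OC)cc(Br)cc3C(=O)C2C(=O)C(F)(F)F)ccc1OC(=O)C(C)(C)C
F4 | step 5 | 4-[(2R)-6-bromo-3-diazo-8-methoxy-4-oxo-3,4-dihydro-2H-chromen-2-yl]-2-methoxyphenyl pivalate | COc1cc([C@H]2Oc3c(OC)cc(Br)cc3C(=O)C2=[N+]=[N-])ccc1OC(=O)C(C)(C)C
F5 | step 5 | 4-[(2R)-5-bromo-7-methoxy-3-(oxomethylidene)-2,3-dihydro-1-benzofuran-2-yl]-2-methoxyphenyl pivalate | COc1cc([C@H]2Oc3c(OC)cc(Br)cc3C2=C=O)ccc1OC(=O)C(C)(C)C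
F6 | step 5 | ethyl (2S,3R)-5-bromo-7-methoxy-2-[3-methoxy-4-(pivaloyloxy)phenyl]-2,3-dihydro-1-benzofuran-3-carboxylate (2,3-cis) | COc1cc([C@H]2Oc3c(OC)cc(Br)cc3[C@H]2C(=O)OCC)ccc1OC(=O)C(C)(C)C
F7 | step 10 | 4-[(2S,3R)-5-[(2S,3R)-5-bromo-3-(hydroxymethyl)-7-methoxy-2,3-dihydro-1-benzofuran-2-yl]-3-(hydroxymethyl)-7-methoxy-2,3-dihydro-1-benzofuran-2-yl]-2-methoxyphenol | COc1cc([C@H]2Oc3c(OC)cc([C@H]4Oc5c(OC)cc(Br)cc5[C@@H]4CO)cc3[C@@H]2CO)ccc1O
F8 | step 10 | 4-[(2S,3R)-5-[(2S,3R)-5-[(E)-3-(tert-butyldimethylsilyloxy)prop-1-en-1-yl]-3-(hydroxymethyl)-7-methoxy-2,3-dihydro-1-benzofuran-2-yl]-3-(hydroxymethyl)-7-methoxy-2,3-dihydro-1-benzofuran-2-yl]-2-methoxyphenol | COc1cc([C@H]2Oc3c(OC)cc([C@H]4Oc5c(OC)cc(/C=C/CO[Si](C)(C)C(C)(C)C)cc5[C@@H]4CO)cc3[C@@H]2CO)ccc1O
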